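Readings and results are calculated on assumed constants, and the scatter is random.

Slowness is the worry here: cedar creeps until about 20.0 h, and a side step may creep on after that. So ask for the end state first, which needs no rate.

| flask | substrate | coupling partner | remark | time |
|---|---|---|---|---|
| cedar | 15 mM | 20 mM | run made earlier |  |
| alder | 15 mM | 67 mM | run made earlier |  |
| north-west | 15 mM | 15.0 mM |  | 2.5 d |
| south-west | 15 mM | 45.0 mM |  | 2.5 d |
| north | 15 mM | 22.5 mM |  | 2.5 d |

| run | time / h | bis adduct / % |
|---|---|---|
| cedar | 2.50 | 19.9 |
| cedar | 4.00 | 25.8 |
| cedar | 6.00 | 31.0 |
| cedar | 10.0 | 35.1 |
| cedar | 20.0 | 36.5 |
| cedar | 30.0 | 36.4 |
| alder | 2.00 | 77.5 |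
| alder | 6.00 | 98.5 |
| alder | 10.0 | 99.4 |
| alder | 15.0 | 99.4 |
| alder | 25.0 | 99.9 |
| alder | 30.0 | 99.9 |

(standard deviation of a reading: 0.3 percentage points)

- percentages count the substrate that a species holds: one side product counts as two
- the numbers in the tables scatter with a standard deviation of 0.3 percentage points
- on the list of suspects stand: substrate + coupling partner -> first product; coupling partner + first product -> bis adduct; substrate + bis adduct -> side product

- which of these holds the largest part of the substrate at the end of north-west (substrate / first product / bis adduct)
- which of these holds the largest part of the substrate at the end of south-west (substrate / first product / bis adduct)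
- which of these holds the largest part of the substrate at the end of north (substrate / first product / bis adduct)
- bis adduct at the end of north, in percent of the substrate charged

Each suspect step leaves [coupling partner] + [bis adduct] − [substrate] unchanged: the first takes one partner and one substrate, the second swaps a partner for a bis adduct, and the third takes one substrate and one bis adduct. So when [coupling partner] reaches zero, bis adduct minus substrate, in percent of the substrate charged, equals the charged partner minus the charged substrate, over the charged substrate. North's 50.0% is this excess share.

The bench rule follows: once [coupling partner] is zero, bis adduct equals the excess share plus the substrate that survives. Cedar's excess share is 33.3% and its plateau reads 36.5%, so you read a surviving substrate of 3.2 percentage points. The rule stops at a partner-to-substrate ratio of 2, below which the partner is the limiting reagent. Alder stands at 4.47, and its excess share of 347% against a reading of 99.9% means partner must remain.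

South-west, at 3.00, should therefore end as bis adduct. North-west has an excess share of 0%, so bis adduct equals substrate, and cedar's small residue puts first product ahead. North has 3.00 times cedar's flattening time and more partner than cedar, so your reckoning puts bis adduct between 50.0% and 53.2%, narrowly leading.

The forecast says first product, bis adduct and bis adduct for north-west, south-west and north, with 50.8% (50.1% to 51.6%) of bis adduct in north: “The same balance holds with the side reaction, so bis narrowly leads”.

    substrate + coupling partner → first product (k = 1.30 /M/min)
    coupling partner + first product → bis adduct (k = 0.320 /M/min)
    substrate + bis adduct → side product (k = 0.0410 /M/min)

At its end, north-west holds 62.8% first product, against 13.2% bis adduct and 13.2% substrate. South-west ends with 99.7% bis adduct. North holds 50.6% bis adduct, 0.573% substrate, 45.4% first product and 0% partner at 2.50 d, so the difference is 50 points, against the excess share 50.0%. In north at 0.0200 d, substrate goes to first product 730 times as fast as to side product. Half of the side step's turnover lies behind 0.539 d, later than the second step's 0.115 d.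

Take north with 14 mM of partner: its excess share is −6.67%, so bis adduct should stand 6.67% below substrate. That flask gives 10.3% against 17.0% with 0% partner, and first product now holds most.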